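Amounts come first: this flask keeps the dawn run's substrate, 10 mM, but holds half its other conformer, 5.00 mM.

| setting | dawn | flask |
|---|---|---|
| substrate | 10 mM | 10 mM |
| other conformer | 10 mM | 5.00 mM |
| remark | run made earlier |  |
| time |  | 25 h |

dawn run (percent of the substrate and other conformer together charged)

| time / h | isomer of the product / % | target / % |
|---|---|---|
| 0.667 | 50.1 | 26.3 |
| 1.33 | 52.7 | 31.2 |
| 3.00 | 52.0 | 37.2 |
| 8.00 | 53.6 | 39.7 |

(standard deviation of a reading: 1 percentage point)

1. share of isomer of the product in isomer of the product plus target at 1.0 min
2. share of isomer of the product in isomer of the product plus target at 25 h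
3. which of isomer of the product and target there is more of at 25 h

- the numbers in the tables scatter by 1 percentage point (one standard deviation)

In the dawn run the isomer of the product moves little after its first reading of 50.1%, but the target is still climbing from 26.3%, so I read two clocks and two pools. From its gap to the last dawn reading, the target shows a half-life near 0.963 h, and 25 h is far longer than that, so I take the end of the new flask to be a plateau.

But with its equal charges, the dawn run leaves open which pool feeds which product. Going by the names, I pair substrate with target and other conformer with isomer of the product. The pair ratio g, isomer per other conformer charged over target per substrate charged, then reads 1.35 at the last dawn reading.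

So in this flask I expect g·c(other conformer)/c(substrate) = 0.675 at 25 h, which is less isomer than target and a share of 40.3%. The earliest reading stands at 0.667 h, so I give no number for 1.0 min.

The forecast pairs them the other way, “substrate gives isomer quickly, and other conformer gives target more slowly”, and it gives 88% at 1.0 min, 69% at 25 h, and isomer of the product ahead.

    substrate ⇌ dormant form (K = 1.10, k = 3.85 × 10⁻⁴ s⁻¹)
    substrate ⇌ other conformer (K = 0.350, k = 9.54 × 10⁻⁵ s⁻¹)
    other conformer → isomer of the product (k = 0.00307 s⁻¹)
    substrate → target (k = 4.73 × 10⁻⁴ s⁻¹)
    substrate + target → side product (k = 0.00759 M⁻¹ s⁻¹)

The flask gives 75.2% at 1.0 min and 44.0% at 25 h, with target ahead. At 25.0 h it holds 52.0% target against 40.9% isomer of the product, in percent of the charge, so its own pair ratio is 1.57 against the dawn reading of 1.35. For the neighbouring flask with 20 mM of other conformer and the same substrate, g gives a share of 73.0%, and that flask holds 70.0%.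

Readings and results stem from a simulated flask with constants of no real substance; the scatter is artificial.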